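Each flask starts from the same amounts of substrate and partner, with no intermediate, and the flasks differ in their temperature history.

| flask | substrate | partner | temperature | time | remark |
|---|---|---|---|---|---|
| cedar | 1.8 M | 1.44 M | 25 °C | 10 min |  |
| alder | 1.8 M | 1.44 M | 5 °C | 10 min |  |
| elm | 1.8 M | 1.44 M |  | 10 min | at 25 °C until 2.0 min, from then on at 5 °C |

    partner + intermediate → target (k1 = 0.0014 M⁻¹ s⁻¹, Ea1 = 69.0 kJ mol⁻¹)
    substrate + target → side product (k2 = 2.5 × 10⁻⁴ M⁻¹ s⁻¹, Ea2 = 66.0 kJ mol⁻¹)
    2 intermediate → homo product (k3 = 0.0016 M⁻¹ s⁻¹, Ea3 = 53.0 kJ mol⁻¹)
    substrate → intermediate (k4 = 9.6 × 10⁻⁴ s⁻¹, Ea4 = 97.0 kJ mol⁻¹)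
    (constants at 25 °C)

- percentages count the substrate that a species holds: one homo product or side product counts as two
- a doubled species enters its step squared and goes two at a time
- the constants hold at 25 °C; other temperatures follow from the activation energies

1. the best flask by amount of target, in percent of the substrate charged; "all alike" if 1.5 percentage points covers them all (cedar / alder / elm / all alike)
2. amount of target at the end, in percent of the substrate charged, cedar
3. amount of target at the end, in percent of the substrate charged, alder
4. amount of target at the end, in percent of the substrate charged, elm

Target forms in two stages: substrate feeds intermediate, and partner captures it. While substrate and partner stay near their charges, both can be frozen. The feed then converts a steady share of the charge per minute, 0.0576 min⁻¹ at the warm temperature and 0.00346 min⁻¹ at the cold one. Capture becomes a pseudo-first-order step whose capture constant is the rate constant of step 1 times the charged partner. That constant is 0.121 min⁻¹ warm and, with step 1 slower by a factor of 7.4, 0.0163 min⁻¹ cold. Target gained is then the capture constant times the mean intermediate times the time.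

Elm looks contradictory by this reckoning. Its warm 2.0 min give 1.39 % of target from the intermediate fed in that time, yet its cold 8.00 min add 1.51 % from that same stock, although capture there is 7.4 times slower. The arithmetic clears this up. The cold stretch lasts 4.00 times as long, and it starts with the full 11.5 % of intermediate, twice the warm mean. That stock barely shrinks, since its cold capture half-life of 42.5 min is longer than the stretch. With 0.181 % from the cold feed, elm reckons to 3.08 %. Alder, cold throughout, reckons to 0.282 %. Cedar reckons to 34.8 %, but that figure reads high, because it lets intermediate pile up to 57.6 % while the warm capture half-life of 5.73 min is shorter than the run. Counting that capture, with substrate and partner still frozen, lowers cedar to 24.2 %, which is still 7.86 times the reckoning for elm, so the reckoning names cedar best.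

The forecast gives 15 % for cedar, 0.25 % for alder and 2.5 % for elm, and says of cedar that “it still clearly makes the most target”.

The simulation gives 14.7 % for cedar, 0.260 % for alder and 2.39 % for elm, so cedar is best. At the end of alder, the capture half-life of intermediate is 43 min and the half-life of substrate by its own step is 3.3 h, each longer than the 10 min run . In elm, the 1.20 % of target standing at 2.00 min, plus the cold capture constant times the 9.69 % of intermediate standing at 5.00 min over the cold stretch, gives 2.46 %, against 2.39 %. In alder, the same constant on half of the final 3.11 % of intermediate over the run gives 0.253 %, against 0.260 %.

All constants are assumed.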